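**Retrosynthetic overview**

- The strategy rests on the tetrahydropyran ring (O1, C2–C6): the ring A aryl at C2, the hydroxyl at C4 and the 2-(ring B)ethyl chain at C6 are all cis, hence all equatorial on one chair. This is the pattern a chair Prins cyclisation with equatorial capture at C4 delivers.
- One disconnection cuts O1–C2, C2–C3 and C4–O together. It gives an aliphatic (S)-homoallylic alcohol (C3–C6 plus the ring B chain) and the ring A benzaldehyde, both as benzyl ethers, joined in CF3CO2H.
- The homoallylic alcohol comes from methyl 3-(4-hydroxyphenyl)propanoate by O-benzylation, half-reduction and Keck allylation. The allylation sets C6, the only centre made by a catalyst; C2 and C4 are relayed from it.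
- Rings A and B are bought. The tetrahydropyran is the only ring formed, in the key step. Trifluoroacetate methanolysis and hydrogenolysis of three benzyl ethers finish the synthesis.

Key step: step 5

Assumption: the Keck allylation is taken to follow its usual sense, (R)-BINOL sending allyl to the Re face of an unbranched aldehyde; because allyl outranks the arylethyl chain, this face corresponds to the (S) descriptor.

**Step 1**
Reactants: 1 methyl 3-(4-hydroxyphenyl)propanoate
Product: 2 methyl 3-[4-(benzyloxy)phenyl]propanoate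
Conditions: BnBr (1.2 equiv), K2CO3 (2 equiv), acetone, reflux
Reagents that add atoms: benzyl bromide, BrCc1ccccc1
Why: Williamson ether synthesis; the phenoxide formed with K2CO3 displaces bromide from benzyl bromide, and the methyl ester is untouched under anhydrous conditions.

**Step 2**
Reactants: 2 methyl 3-[4-(benzyloxy)phenyl]propanoate
Product: 4 3-[4-(benzyloxy)phenyl]propanal, via aluminium hemiacetal 3 (not isolated)
Conditions: iBu2AlH (DIBAL-H, 1.05 equiv), CH2Cl2, −78 °C; MeOH, then aq. potassium sodium tartrate, rt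
Reagents that add atoms: none
Why: Partial ester reduction with DIBAL-H; the tetrahedral aluminium hemiacetal 3 persists at −78 °C and releases the aldehyde only on aqueous work-up, which should limit over-reduction, and the benzyl ether is inert.

**Step 3**
Reactants: 4 3-[4-(benzyloxy)phenyl]propanal; 5 allyltributylstannane
Product: 7 (S)-1-[4-(benzyloxy)phenyl]hex-5-en-3-ol, via tributylstannyl ether 6 (not isolated)
Conditions: (R)-BINOL (20 mol%), Ti(OiPr)4 (10 mol%), 4 Å MS, CH2Cl2, reflux 1 h; then 4 and 5 (1.2 equiv), −20 °C, 72 h; aq. KF work-up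
Reagents that add atoms: none
Why: Keck asymmetric allylation; the BINOL–titanium Lewis acid activates the aldehyde and the stannane delivers allyl to its Re face, which sets the (S)-carbinol centre (future C6), and the stannyl ether 6 is cleaved on work-up.

**Step 4**
Reactants: 8 3,4-dihydroxy-5-methoxybenzaldehyde
Product: 9 3,4-bis(benzyloxy)-5-methoxybenzaldehyde
Conditions: BnBr (2.4 equiv), K2CO3 (3 equiv), DMF, 60 °C, N2
Reagents that add atoms: benzyl bromide, BrCc1ccccc1
Why: Double Williamson etherification of the catechol; the aldehyde and the aryl methyl ether do not react.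

**Step 5**
Reactants: 7 (S)-1-[4-(benzyloxy)phenyl]hex-5-en-3-ol; 9 3,4-bis(benzyloxy)-5-methoxybenzaldehyde (1.2 equiv)
Product: 11 (2S,4R,6S)-2-[3,4-bis(benzyloxy)-5-methoxyphenyl]-6-{2-[4-(benzyloxy)phenyl]ethyl}tetrahydro-2H-pyran-4-yl trifluoroacetate, via oxocarbenium ion 10 (not isolated)
Conditions: CF3CO2H (20 equiv), CH2Cl2, 0 °C to rt, argon; sat. aq. NaHCO3 quench
Reagents that add atoms: trifluoroacetic acid, OC(=O)C(F)(F)F
Why: Prins cyclisation of a homoallylic alcohol with an aryl aldehyde, a known way to all-cis 2,6-disubstituted tetrahydropyran-4-ols: acid-promoted condensation of the hydroxyl of 7 with 9 and loss of water form O1–C2 and give the (E)-oxocarbenium ion 10 conjugated to ring A, the terminal alkene carbon attacks its carbon to form C2–C3, and trifluoroacetate captures the resulting C4 cation to form C4–O. The pyran closes in a 6-endo-trig mode (the C=O+ bond lies inside the forming ring) through a chair transition state. C2 is controlled by the C6 centre of 7, because the arylethyl chain and ring A both take equatorial positions on the chair of the (E)-ion, which makes C2 and C6 cis; C4 is controlled by the delocalised tetrahydropyranyl cation, which takes the nucleophile equatorially and so gives the all-cis (2S,4R,6S) ring. The step needs cyclisation to outrun 2-oxonia-Cope exchange and C–O ionisation; this is secured by placing the stereocentre on the aliphatic, non-benzylic carbinol, so that C6–O cannot ionise and an oxonia-Cope shift would trade the aryl-conjugated oxocarbenium ion for a less stable aliphatic one. The 4-benzyloxy group of ring A is flanked by two ortho oxygens and twisted out of conjugation, so the aldehyde should stay electrophilic enough, and aryl benzyl ethers should tolerate dilute CF3CO2H for a short time at or below rt.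

**Step 6**
Reactants: 11 the all-cis tetrahydropyran-4-yl trifluoroacetate
Product: 12 (2S,4R,6S)-2-[3,4-bis(benzyloxy)-5-methoxyphenyl]-6-{2-[4-(benzyloxy)phenyl]ethyl}tetrahydro-2H-pyran-4-ol
Conditions: K2CO3 (0.2 equiv), MeOH, rt
Reagents that add atoms: none
Why: Base-catalysed transesterification (methanolysis) of the very electrophilic trifluoroacetate; cleavage is at the acyl–oxygen bond, so the C4 configuration is untouched and the benzyl ethers are inert.

**Step 7**
Reactants: 12 the tribenzyl tetrahydropyran-4-ol
Product: 13 (2S,4R,6S)-2-(3,4-dihydroxy-5-methoxyphenyl)-6-[2-(4-hydroxyphenyl)ethyl]tetrahydro-2H-pyran-4-ol (target)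
Conditions: H2 (1 atm), 10% Pd/C, EtOAc, rt; stopped after uptake of three equivalents; filtration under argon
Reagents that add atoms: none
Why: Catalytic hydrogenolysis of aryl benzyl ethers; the three O–CH2Ph bonds, which release phenols, should cleave well before the cyclic secondary benzylic C2–O1 bond, and no stereocentre is touched.

**Compound list**

1 | methyl 3-(4-hydroxyphenyl)propanoate | COC(=O)CCc1ccc(O)cc1 | starting material
2 | methyl 3-[4-(benzyloxy)phenyl]propanoate | COC(=O)CCc1ccc(OCc2ccccc2)cc1 | intermediate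
3 | {3-[4-(benzyloxy)phenyl]-1-methoxypropoxy}diisobutylaluminium (aluminium hemiacetal, racemic at the acetal carbon) | COC(CCc1ccc(OCc2ccccc2)cc1)O[Al](CC(C)C)CC(C)C | intermediate
4 | 3-[4-(benzyloxy)phenyl]propanal | O=CCCc1ccc(OCc2ccccc2)cc1 | intermediate
5 | allyltributylstannane | C=CC[Sn](CCCC)(CCCC)CCCC | starting material
6 | tributyl{[(3S)-1-(4-(benzyloxy)phenyl)hex-5-en-3-yl]oxy}stannane | C=CC[C@H](CCc1ccc(OCc2ccccc2)cc1)O[Sn](CCCC)(CCCC)CCCC | intermediate
7 | (S)-1-[4-(benzyloxy)phenyl]hex-5-en-3-ol | C=CC[C@H](CCc1ccc(OCc2ccccc2)cc1)O | intermediate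
8 | 3,4-dihydroxy-5-methoxybenzaldehyde | COc1cc(C=O)cc(O)c1O | starting material
9 | 3,4-bis(benzyloxy)-5-methoxybenzaldehyde | COc1cc(C=O)cc(OCc2ccccc2)c1OCc3ccccc3 | intermediate
10 | (E)-oxocarbenium ion from 7 and 9, O-[(3S)-1-(4-(benzyloxy)phenyl)hex-5-en-3-yl], trifluoroacetate salt | C=CC[C@H](CCc1ccc(OCc2ccccc2)cc1)/[O+]=C/c1cc(OC)c(OCc2ccccc2)c(OCc2ccccc2)c1.[O-]C(=O)C(F)(F)F | intermediate
11 | (2S,4R,6S)-2-[3,4-bis(benzyloxy)-5-methoxyphenyl]-6-{2-[4-(benzyloxy)phenyl]ethyl}tetrahydro-2H-pyran-4-yl trifluoroacetate (all-cis) | COc1cc([C@@H]2C[C@H](OC(=O)C(F)(F)F)C[C@H](CCc3ccc(OCc4ccccc4)cc3)O2)cc(OCc5ccccc5)c1OCc6ccccc6 | intermediate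
12 | (2S,4R,6S)-2-[3,4-bis(benzyloxy)-5-methoxyphenyl]-6-{2-[4-(benzyloxy)phenyl]ethyl}tetrahydro-2H-pyran-4-ol (all-cis) | COc1cc([C@@H]2C[C@H](O)C[C@H](CCc3ccc(OCc4ccccc4)cc3)O2)cc(OCc5ccccc5)c1OCc6ccccc6 | intermediate
13 | (2S,4R,6S)-2-(3,4-dihydroxy-5-methoxyphenyl)-6-[2-(4-hydroxyphenyl)ethyl]tetrahydro-2H-pyran-4-ol (all-cis) | COc1cc([C@@H]2C[C@H](O)C[C@H](CCc3ccc(O)cc3)O2)cc(O)c1O | target

**Step count**

Total: 7 steps. Longest linear sequence: 6 steps (steps 1, 2, 3, 5, 6, 7).

**Steps most likely to fail**

Step 5 (Prins cyclisation). The stabilised oxocarbenium ion may cyclise slowly. That would leave time for 2-oxonia-Cope exchange of the side chains, for erosion of enantiopurity, and for acid-promoted loss or migration of benzyl groups. The fallback sets out from 9 and 7 and comes back at 12. It forms the same cation irreversibly from an α-acetoxy ether under a Lewis acid, without strong protic acid. Aldehyde 9 would be oxidised (NaClO2, NaH2PO4, 2-methyl-2-butene, tBuOH/H2O) to 3,4-bis(benzyloxy)-5-methoxybenzoic acid F1. Esterification with 7 (EDC·HCl, DMAP, CH2Cl2) should give (S)-1-[4-(benzyloxy)phenyl]hex-5-en-3-yl 3,4-bis(benzyloxy)-5-methoxybenzoate F2. Reductive acetylation (iBu2AlH, CH2Cl2, −78 °C; then Ac2O, pyridine, DMAP) should give [3,4-bis(benzyloxy)-5-methoxyphenyl]{[(3S)-1-(4-(benzyloxy)phenyl)hex-5-en-3-yl]oxy}methyl acetate F3 as a mixture of acetal epimers. Treatment with BF3·OEt2 and AcOH in hexane/CH2Cl2 at 0 °C should then close the ring to the all-cis tetrahydropyran-4-yl acetate F4. K2CO3 in MeOH would convert F4 into 12.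

Step 7 (hydrogenolysis). Over-reduction may open the electron-rich 2-aryltetrahydropyran at the benzylic C2–O1 bond in competition with debenzylation, and the free catechol may oxidise in air during isolation. The fallback sets out from 7 and 8 and comes back at 13. It uses acyl protection throughout, so that no hydrogenation is needed. The benzyl ether of 7 would be removed before the pyran exists (BCl3, pentamethylbenzene, CH2Cl2, −78 °C, which should spare the alkene and the secondary alcohol) to give (S)-4-(3-hydroxyhex-5-en-1-yl)phenol F5. Selective acetylation of the phenol (Ac2O, aq. NaOH, 0 °C) should give (S)-4-(3-hydroxyhex-5-en-1-yl)phenyl acetate F6. Catechol 8 would be acetylated (Ac2O, pyridine) to 3,4-diacetoxy-5-methoxybenzaldehyde F7. The same CF3CO2H Prins cyclisation of F6 with F7 should give (2S,4R,6S)-2-(3,4-diacetoxy-5-methoxyphenyl)-6-[2-(4-acetoxyphenyl)ethyl]tetrahydro-2H-pyran-4-yl trifluoroacetate F8; aryl acetates are stable to CF3CO2H and make the aldehyde more electrophilic. K2CO3 in degassed MeOH under argon, followed by acidification, should cleave the trifluoroacetate and the three aryl acetates in one operation to give 13.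

Step 3 (Keck allylation). Conversion may stall and the enantioselectivity of the moisture-sensitive titanium–BINOL catalyst may vary from run to run; tin residues may also be hard to remove. The fallback sets out from 4 and comes back at 7. It is an iridium-catalysed transfer-hydrogenative allylation with allyl acetate as the allyl source: [Ir(cod)Cl]2, (R)-BINAP, 4-chloro-3-nitrobenzoic acid, Cs2CO3, allyl acetate, iPrOH as reductant, THF, 100 °C. The (R)-ligand is expected to give the (S)-alcohol, and the sense would be confirmed by Mosher ester analysis before scale-up. No new compound is made on this path (F0).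

**Further compounds**

F1 | step 5 | 3,4-bis(benzyloxy)-5-methoxybenzoic acid | COc1cc(C(=O)O)cc(OCc2ccccc2)c1OCc3ccccc3
F2 | step 5 | (S)-1-[4-(benzyloxy)phenyl]hex-5-en-3-yl 3,4-bis(benzyloxy)-5-methoxybenzoate | C=CC[C@H](CCc1ccc(OCc2ccccc2)cc1)OC(=O)c1cc(OC)c(OCc2ccccc2)c(OCc2ccccc2)c1
F3 | step 5 | [3,4-bis(benzyloxy)-5-methoxyphenyl]{[(3S)-1-(4-(benzyloxy)phenyl)hex-5-en-3-yl]oxy}methyl acetate (acetal epimers) | C=CC[C@H](CCc1ccc(OCc2ccccc2)cc1)OC(OC(C)=O)c1cc(OC)c(OCc2ccccc2)c(OCc2ccccc2)c1
F4 | step 5 | (2S,4R,6S)-2-[3,4-bis(benzyloxy)-5-methoxyphenyl]-6-{2-[4-(benzyloxy)phenyl]ethyl}tetrahydro-2H-pyran-4-yl acetate | COc1cc([C@@H]2C[C@H](OC(C)=O)C[C@H](CCc3ccc(OCc4ccccc4)cc3)O2)cc(OCc5ccccc5)c1OCc6ccccc6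
F5 | step 7 | (S)-4-(3-hydroxyhex-5-en-1-yl)phenol | C=CC[C@H](CCc1ccc(O)cc1)O
F6 | step 7 | (S)-4-(3-hydroxyhex-5-en-1-yl)phenyl acetate | C=CC[C@H](CCc1ccc(OC(C)=O)cc1)O
F7 | step 7 | 3,4-diacetoxy-5-methoxybenzaldehyde | COc1cc(C=O)cc(OC(C)=O)c1OC(C)=O
F8 | step 7 | (2S,4R,6S)-2-(3,4-diacetoxy-5-methoxyphenyl)-6-[2-(4-acetoxyphenyl)ethyl]tetrahydro-2H-pyran-4-yl trifluoroacetate | COc1cc([C@@H]2C[C@H](OC(=O)C(F)(F)F)C[C@H](CCc3ccc(OC(C)=O)cc3)O2)cc(OC(C)=O)c1OC(C)=O
F0 | step 3 | none | none
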